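**Retrosynthetic overview**
- Ring C is cut at C2–C3 and at C4–C4a: a formal [4+2] union of an aryl 2-oxadiene oxocarbenium ion (C4a=C8a–O1=C2) with a two-carbon ketene surrogate, ethoxyacetylene, which supplies C3 and C4.
- Enabling feature: the 3,4,5-trimethoxyphenoxy ring A. Its ether oxygen O1 carries the cation at C2, and its two ortho carbons are equivalent and each para to a methoxy group, so the Friedel–Crafts closure at C4a has no regiochemical choice.
- The oxocarbenium precursor is a benzotriazole O-aryl aminal, made from veratraldehyde, benzotriazole and 3,4,5-trimethoxyphenol; its racemic centre is erased on ionisation.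
- Rings A and B are bought. Ring C is the only ring formed, in the last step, together with the C4 carbonyl and the C2 stereocentre.

Key step: step 3

Assumption: of the two antipodes of the chiral acid, the form used in step 3 is taken to be the one that leaves the Si face of the oxocarbenium carbon open (Si-face attack corresponds to 2S); a test run shows which form that is.

Step 1
Reactants: 1 3,4-dimethoxybenzaldehyde (veratraldehyde); 2 1H-benzotriazole
Product: 4 (±)-1-[chloro(3,4-dimethoxyphenyl)methyl]-1H-benzotriazole, via hemiaminal 3 (not isolated)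
Conditions: SOCl2 (1.2 equiv), CHCl3, 0 °C to reflux; evaporate, use crude
Reagents that add atoms: thionyl chloride, O=S(Cl)Cl
Why: Benzotriazole adds reversibly to the aldehyde to give hemiaminal 3, whose hydroxyl is exchanged for chloride through the chlorosulfite (benzotriazole–aldehyde–thionyl chloride condensation, a deoxychlorination); the new centre is racemic and is erased in step 3.

Step 2
Reactants: 4 (±)-1-[chloro(3,4-dimethoxyphenyl)methyl]-1H-benzotriazole; 5 3,4,5-trimethoxyphenol
Product: 7 (±)-1-[(3,4-dimethoxyphenyl)(3,4,5-trimethoxyphenoxy)methyl]-1H-benzotriazole, via sodium phenoxide 6 (not isolated)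
Conditions: NaH (1.1 equiv), DMF, 0 °C; then 4 in THF, 0 °C to rt
Reagents that add atoms: none
Why: Williamson-type O-alkylation of the phenoxide by the activated benzylic chloride of a 1-(α-chloroalkyl)benzotriazole, with the dipolar aprotic solvent favouring attack through oxygen over carbon; the centre stays racemic and is erased in step 3.

Step 3
Reactants: 7 (±)-1-[(3,4-dimethoxyphenyl)(3,4,5-trimethoxyphenoxy)methyl]-1H-benzotriazole; 8 ethoxyacetylene (ethoxyethyne, commercial solution in hexanes)
Product: 12 (2S)-5,6,7,3',4'-pentamethoxyflavanone, via aryl oxocarbenium ion 9 (not isolated), via ketenium ion 10 (not isolated), via enol ether 11 (not isolated)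
Conditions: imidodiphosphorimidate Brønsted acid HN[P(=NSO2CF3)(O,O'-binaphthyl)]2 built from two 3,3'-bis[3,5-bis(trifluoromethyl)phenyl]-1,1'-binaphthalene-2,2'-diol units of like configuration (5 mol %, antipode chosen for the 2S product), 8 (3 equiv, added slowly), toluene/CH2Cl2 4:1, −60 °C; then 1 M aq. HCl, THF, 0 °C
Reagents that add atoms: water, O
Why: Proposed new method: a catalytic enantioselective oxa-Povarov-type formal [4+2] annulation with an ynol ether as ketene surrogate, in which the acid protonates N3 of the benzotriazolyl group of 7, neutral benzotriazole leaves to give the (E)-oxocarbenium ion 9 paired with the confined chiral anion, the nucleophilic terminal carbon of 8 adds to C2 to give ketenium ion 10, the ring A carbon ortho to O1 and para to a methoxy group captures its sp carbon, loss of the proton returns the catalyst and leaves enol ether 11, and the acidic work-up hydrolyses 11 to the ketone. The closest known reaction types are the SnCl4-mediated oxa-Povarov reaction of aryl oxocarbenium ions with alkenes, the Povarov reaction of N-aryl iminium ions with alkynes and ynamides, the Friedel–Crafts capture of ketenium ions generated from ynol ethers, and enantioselective additions of pi-nucleophiles to oxocarbenium ions paired with chiral imidodiphosphorimidate anions. Ring C closes by a six-membered Friedel–Crafts attack on the digonal ketenium carbon (6-exo-dig with respect to its C=O+ pi bond, the C3=C4 bond ending up inside the ring), the in-plane pi* orbital of that bond pointing at the tethered arene. The only new stereocentre, C2, is set in the irreversible C2–C3 bond formation, where the chiral anion is expected to cover the Re face of 9 so that 8 adds to the Si face, which corresponds to 2S. The step needs ionisation at C–N and not at C–OAr (secured by protonation of the basic benzotriazole nitrogen), six-ring closure onto ring A in preference to five-ring closure onto ring B or oxete formation at O1 (secured by the higher nucleophilicity of the trimethoxyphenoxy carbon and the ring size), and no regiochemical choice on ring A because its two ortho carbons are equivalent. Scrambling of C2 is avoided by quenching cold and keeping the flavanone away from base, which would open it to the chalcone.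

**Compound list**
1 | 3,4-dimethoxybenzaldehyde (veratraldehyde) | COc1ccc(C=O)cc1OC | starting material
2 | 1H-benzotriazole | c1ccc2[nH]nnc2c1 | starting material
3 | (±)-(1H-benzotriazol-1-yl)(3,4-dimethoxyphenyl)methanol | COc1ccc(C(O)n2nnc3ccccc32)cc1OC | intermediate
4 | (±)-1-[chloro(3,4-dimethoxyphenyl)methyl]-1H-benzotriazole | COc1ccc(C(Cl)n2nnc3ccccc32)cc1OC | intermediate
5 | 3,4,5-trimethoxyphenol | COc1cc(O)cc(OC)c1OC | starting material
6 | sodium 3,4,5-trimethoxyphenoxide | COc1cc([O-])cc(OC)c1OC.[Na+] | intermediate
7 | (±)-1-[(3,4-dimethoxyphenyl)(3,4,5-trimethoxyphenoxy)methyl]-1H-benzotriazole | COc1ccc(C(Oc2cc(OC)c(OC)c(OC)c2)n2nnc3ccccc32)cc1OC | intermediate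
8 | ethoxyacetylene (ethoxyethyne) | C#COCC | starting material
9 | (E)-[(3,4-dimethoxyphenyl)methylidene](3,4,5-trimethoxyphenyl)oxonium, as ion pair with the catalyst anion | COc1ccc(/C=[O+]/c2cc(OC)c(OC)c(OC)c2)cc1OC | intermediate
10 | (S)-[3-(3,4-dimethoxyphenyl)-3-(3,4,5-trimethoxyphenoxy)prop-1-en-1-ylidene](ethyl)oxonium, as ion pair with the catalyst anion | COc1ccc([C@H](C=C=[O+]CC)Oc2cc(OC)c(OC)c(OC)c2)cc1OC | intermediate
11 | (2S)-2-(3,4-dimethoxyphenyl)-4-ethoxy-5,6,7-trimethoxy-2H-chromene | COc1ccc([C@@H]2C=C(OCC)c3c(cc(OC)c(OC)c3OC)O2)cc1OC | intermediate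
12 | (2S)-5,6,7,3',4'-pentamethoxyflavanone [(2S)-2-(3,4-dimethoxyphenyl)-5,6,7-trimethoxychroman-4-one] | COc1ccc([C@@H]2CC(=O)c3c(cc(OC)c(OC)c3OC)O2)cc1OC | target

**Total step count:** 3
**Longest linear sequence:** 3 (1 → 4 → 7 → 12)

**Steps most likely to fail**

Step 3 (Proposed new method). What may go wrong: poor facial discrimination in the addition of the ynol ether to the ion pair; capture of the ketenium ion by the ether oxygen (oxete formation and ring opening to a cinnamate) or by benzotriazole instead of by ring A; acid-triggered consumption of the ynol ether before it meets the oxocarbenium ion. The fallback uses known chemistry, sets out from 5 and comes back at 12. Friedel–Crafts acetylation of 5 ortho to the hydroxyl (AcOH, BF3·OEt2, 80 °C) would give 1-(6-hydroxy-2,3,4-trimethoxyphenyl)ethanone F1. Condensation with N,N-dimethylformamide dimethyl acetal (toluene, 100 °C) would give the enaminone (E)-3-(dimethylamino)-1-(6-hydroxy-2,3,4-trimethoxyphenyl)prop-2-en-1-one F2. Aqueous HCl in CH2Cl2 would close F2 to 5,6,7-trimethoxy-4H-chromen-4-one F3. Asymmetric conjugate addition of commercial (3,4-dimethoxyphenyl)boronic acid to F3 would then give 12; conditions: Pd(OCOCF3)2, the 4-tert-butyl-2-(pyridin-2-yl)-4,5-dihydrooxazole ligand in the antipode that delivers 2S, NH4PF6, H2O, 1,2-dichloroethane, 60 °C.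

Step 2. What may go wrong: alkylation of the ambident phenoxide at its electron-rich ring carbons instead of at oxygen, and hydrolysis or ionisation of the labile chloride before it is trapped. The fallback forms the O1–C2 bond by acylation, sets out from 5 and comes back at oxocarbenium ion 9 inside step 3. Schotten–Baumann acylation of 5 with commercial 3,4-dimethoxybenzoyl chloride (aq. NaOH, CH2Cl2) would give 3,4,5-trimethoxyphenyl 3,4-dimethoxybenzoate F4. Reduction with DIBAL-H (CH2Cl2, −78 °C) would give the aluminium hemiacetal [(3,4-dimethoxyphenyl)(3,4,5-trimethoxyphenoxy)methoxy]diisobutylalane F5. Trapping F5 in the same flask with Ac2O, pyridine and DMAP (reductive acetylation of an ester) would give (±)-(3,4-dimethoxyphenyl)(3,4,5-trimethoxyphenoxy)methyl acetate F6. Under the conditions of step 3, F6 would lose acetic acid and give 9.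

Step 1. What may go wrong: over-reaction of the electron-rich aldehyde to the bis(benzotriazolyl) aminal, and incomplete chlorination or decomposition of the easily ionised chloride on concentration. The fallback builds the same chloride from the benzylic carbanion, sets out from 2 and comes back at 4. N-Alkylation of 2 with commercial 3,4-dimethoxybenzyl chloride (K2CO3, DMF, rt; the 1-isomer is separated from the 2-isomer) would give 1-(3,4-dimethoxybenzyl)-1H-benzotriazole F7. Deprotonation with n-BuLi (THF, −78 °C) would give the benzotriazole-stabilised benzylic lithium compound F8. Electrophilic chlorination of F8 with hexachloroethane would give 4.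

**Further compounds**
F1 | step 3 | 1-(6-hydroxy-2,3,4-trimethoxyphenyl)ethanone | CC(=O)c1c(O)cc(OC)c(OC)c1OC
F2 | step 3 | (E)-3-(dimethylamino)-1-(6-hydroxy-2,3,4-trimethoxyphenyl)prop-2-en-1-one | CN(C)/C=C/C(=O)c1c(O)cc(OC)c(OC)c1OC
F3 | step 3 | 5,6,7-trimethoxy-4H-chromen-4-one | COc1cc2occc(=O)c2c(OC)c1OC
F4 | step 2 | 3,4,5-trimethoxyphenyl 3,4-dimethoxybenzoate | COc1ccc(C(=O)Oc2cc(OC)c(OC)c(OC)c2)cc1OC
F5 | step 2 | (±)-[(3,4-dimethoxyphenyl)(3,4,5-trimethoxyphenoxy)methoxy]diisobutylalane | COc1ccc(C(O[Al](CC(C)C)CC(C)C)Oc2cc(OC)c(OC)c(OC)c2)cc1OC
F6 | step 2 | (±)-(3,4-dimethoxyphenyl)(3,4,5-trimethoxyphenoxy)methyl acetate | COc1ccc(C(OC(C)=O)Oc2cc(OC)c(OC)c(OC)c2)cc1OC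
F7 | step 1 | 1-(3,4-dimethoxybenzyl)-1H-benzotriazole | COc1ccc(Cn2nnc3ccccc32)cc1OC
F8 | step 1 | [(1H-benzotriazol-1-yl)(3,4-dimethoxyphenyl)methyl]lithium | [Li+].COc1ccc([CH-]n2nnc3ccccc32)cc1OC
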